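## The problem

The target **12** is a 2,3-dihydrobenzofuran neolignan. Benzene ring A is fused through C3a and C7a to the oxygen heterocycle, ring B (O1, C2, C3). C2 carries a 3,4,5-trimethoxyphenyl group (ring C), C3 a methyl group, C7 a methoxy group and C5 an (E)-prop-1-enyl chain. The only stereocentres are the adjacent C2 and C3, both R, which places ring C and the methyl group trans on ring B; both the absolute and the relative configuration have to be controlled. Either centre could steer the other, but it is cleaner to fix both on an open-chain precursor, where one reagent sets them together. C2 is a benzylic ether carbon next to an electron-rich ring and ionises under protic or Lewis acid with loss of configuration. The C5 propenyl styrene does not survive hydrogenation catalysts, electrophiles or strong acid and has to be E, so the olefin belongs at the end and acid is excluded once ring B is closed. The enabling feature lies in ring A: C7a, the carbon that bears O1, is para to C5. A π-acceptor at C5 that can later be turned into the propenyl group therefore makes C7a electrophilic, and O1–C7a can be formed by displacing a halide without touching C2 or C3. Ring A then reduces to a 1,2,3,5-tetrasubstituted benzene with a coupling handle at the future C3a and a leaving group at the future C7a.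

## Retrosynthesis

**Propenyl group.** The C=C bond of the side chain is cut first, leading from **12** to aldehyde **10** and the two-carbon sulfone **11**. A cross-coupling at C5 would need a halide there, and a halide would not activate C7a. Carrying the styrene through the earlier steps would expose it to a hydrogenation catalyst. The forward reaction (Julia–Kocienski olefination) must be E-selective and run under base only, which suits the acid-labile C2 ether.

**Aldehyde to nitrile.** Aldehyde **10** is traced to nitrile **8** by a change of oxidation level. The nitrile is the better form for the ring closure: it is the strongest simple para acceptor, it has no carbonyl carbon that an alkoxide could attack, and it tolerates the palladium and ruthenium steps. The forward step is a partial hydride reduction with hydrolysis of the aldimine **9**.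

**Ring B (key disconnection).** O1–C7a is cut, opening **8** to the acyclic fluoro alcohol **7**. The neighbouring cut, O1–C2, would pass through a benzylic cation or an SN2 inversion at a hindered benzylic centre and would put C2 at risk. Cutting C3–C3a in the bicycle offers no simple forward reaction. With the O1–C7a cut, both stereocentres already exist in **7** and no bond to either is made or broken. The forward reaction only has to be an ipso substitution at C7a, which the para nitrile and fluoride as nucleofuge provide.

**Both stereocentres.** Alcohol **7** is traced to the racemic α-aryl ketone **6** by removing the carbinol hydrogen. Because C2 of the propanone chain lies between a ketone and an electron-poor aryl ring, its configuration is labile. A single enantioselective hydrogenation under dynamic kinetic resolution can therefore set C1 and C2 together from racemic material. This is simpler than any sequence that builds the two centres one after the other, and the precursor has no stereochemistry at all.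

**Joining the two aromatic halves.** The C–C bond between the ketone α-carbon and ring A (the future C3–C3a) is cut, giving aryl bromide **4** and propiophenone **5**. The alternative cut between the carbinol carbon and the methine would require a configurationally defined benzylic nucleophile. The chosen cut is a convergent ketone α-arylation of two simple partners, and it must proceed with a weak base so that the nitrile and the activated C–F bond survive.

**Ring A building block.** Bromide **4** is traced through the diazonium salt **3** to the bromoaniline **2** (C–F from C–N, Balz–Schiemann) and then to the commercial aminonitrile **1** (ortho bromination). The amino group first directs the bromine to the only free ortho position and is then exchanged for fluorine, so the pattern Br / F / OMe around the ring follows from the starting material without any selectivity problem.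

## Roads not taken

**Alternative 1:** Dötz benzannulation onto a preformed dihydrofuran. Ring A would be cut at C6–C7, C4–C5 and C3a–C4. In the forward step the zerovalent chromium carbene complex **A2**, which already contains ring B with both stereocentres, is heated with the conjugated enyne **A3**. Alkyne insertion, carbonyl insertion and electrocyclisation give the C4 phenol **A1**. Its merits are real: three C–C bonds and a ring form in one step, the regiochemistry follows from the terminal alkyne, and the propenyl group arrives with the alkyne, so no late olefination is needed. In that respect it is better than the chosen plan. Its weak points for this target are these: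
- The reaction leaves a hydroxyl group at C4 that the target lacks; removing it costs at least two further steps next to the styrene.
- It uses stoichiometric chromium.
- It needs an enantiopure 2,3-disubstituted dihydrofuran, which is an acid-sensitive enol ether and needs its own asymmetric synthesis before it can be metallated and turned into **A2**.
- The product **A1** is an electron-rich hydroquinone monoether that oxidises easily.

The chosen plan sets against the higher convergence of this road a sequence in which every atom introduced stays in the target and the stereocentres come from one catalytic step.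

**Alternative 2:** gold-catalysed furan–yne phenol synthesis. Rings A and B would both be cut: C3a–C7a and C6–C7. In the forward step a carbophilic gold catalyst activates the ethynyl ether **A5**. The furan carbon attacks the oxygen-bearing alkyne carbon, the opened furan recloses on the terminal alkyne carbon, and the furan oxygen ends as the C7 hydroxyl of phenol **A4**. Building both rings in one catalytic, atom-economical step from a non-aromatic precursor is more elegant than anything in the chosen plan, and no carbon–fluorine chemistry is needed. The weak points:
- The ynol ether of a hindered secondary benzylic alcohol is hard to make and thermally fragile.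
- The Lewis acidic catalyst can ionise the trimethoxybenzylic C–O bond and erase C2.
- The behaviour of an oxygen-substituted alkyne in this phenol synthesis is much less certain than that of the usual propargyl tethers.
- The stereodefined furyl carbinol behind **A5** still needs its own asymmetric synthesis.
- After the key step four operations remain (O-methylation at C7, desilylation, oxidation, olefination), against two in the chosen plan.

The chosen plan offers a ring closure of a thoroughly established type and a shorter endgame.

**Alternative 3:** stereoconvergent capture of a benzylic cation by a phenol. Here O1–C2 is cut. Acid ionises the benzylic alcohol of **A7** (either C1 epimer) to the ring-C-stabilised cation, and the ortho phenol oxygen closes ring B trans to the C3 methyl group, giving aldehyde **A6**, which is identical with compound **10** of the chosen route. This road is better than the chosen one in several respects: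
- The carbinol configuration is irrelevant, so a poor diastereomer ratio in the reduction is forgiven.
- The ring-A partner is a phenol, so no C–F bond has to be made.
- The aldehyde is carried directly, which saves the nitrile reduction.

Its weak points are stereochemical:
- C3 is the only controlling centre and must be set on its own. In the ketone stage it is epimerisable, so a dynamic reduction or another asymmetric step is needed anyway.
- The cation sits next to the C3–H bond. Loss of that proton gives a conjugated trisubstituted stilbene, and acid-mediated re-addition of the phenol would then erode the configuration at C3.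
- The trans outcome rests on a kinetic or thermodynamic preference, not on a stereospecific event.
- The 3,4,5-trimethoxyphenyl cation is less stabilised than a simple para-alkoxybenzyl cation, which calls for stronger acid and favours the elimination.

The chosen plan is about one step longer, but no bond to C2 or C3 is broken in its ring closure, so the configuration set in the hydrogenation is transferred without loss.

Key step: step 5

Assumption: the sense of induction of the hydrogenation catalyst in step 4 is assigned by analogy with simple aryl alkyl ketones, for which the (S)-XylBINAP/(S)-DAIPEN complex gives (R)-carbinols; should the opposite sense be found, the enantiomeric complex is used with no other change. Compounds **1**, **5** and **11** are taken to be commercial.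

## Route

Step 1
Reactants: 1 4-amino-3-methoxybenzonitrile
Product: 2 4-amino-3-bromo-5-methoxybenzonitrile
Conditions: NBS, MeCN, 0 °C → rt
Reagents that add atoms: N-bromosuccinimide, O=C1CCC(=O)N1Br
Why: Electrophilic aromatic bromination directed by the amino group, the strongest donor; its para position is blocked by the nitrile and one ortho position by the methoxy group, so bromine should enter only at C5.

Step 2
Reactants: 2 4-amino-3-bromo-5-methoxybenzonitrile
Product: 4 3-bromo-4-fluoro-5-methoxybenzonitrile, via diazonium tetrafluoroborate 3 (not isolated)
Conditions: NOBF4, MeCN, −20 → 0 °C; then 1,2-dichlorobenzene, 110–120 °C (MeCN distilled off)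
Reagents that add atoms: nitrosonium tetrafluoroborate, N#[O+].F[B-](F)(F)F
Why: Balz–Schiemann reaction: the weakly basic aniline is diazotised by NO+, and thermal loss of N2 from 3 gives an aryl cation that takes fluoride from BF4−; the ortho methoxy donor is expected to offset the retarding para nitrile.

Step 3
Reactants: 4 3-bromo-4-fluoro-5-methoxybenzonitrile; 5 1-(3,4,5-trimethoxyphenyl)propan-1-one
Product: 6 racemic 4-fluoro-3-methoxy-5-[1-oxo-1-(3,4,5-trimethoxyphenyl)propan-2-yl]benzonitrile
Conditions: Pd(OAc)2 (2 mol %), XPhos (4 mol %), K3PO4, toluene, 80 °C
Reagents that add atoms: none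
Why: Palladium-catalysed ketone α-arylation (Buchwald–Hartwig type): oxidative addition of the C–Br bond to zerovalent palladium, exchange with the potassium enolate of 5 and C–C reductive elimination from the bulky biarylphosphine complex. The weak, non-nucleophilic base K3PO4 is chosen so that the nitrile and the activated C–F bond are left alone; the new stereocentre is formed racemic and is meant to stay labile.

Step 4
Reactants: 6 racemic 4-fluoro-3-methoxy-5-[1-oxo-1-(3,4,5-trimethoxyphenyl)propan-2-yl]benzonitrile
Product: 7 4-fluoro-3-[(1R,2R)-1-hydroxy-1-(3,4,5-trimethoxyphenyl)propan-2-yl]-5-methoxybenzonitrile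
Conditions: trans-RuCl2[(S)-xylbinap][(S)-daipen] (0.5 mol %), KOt-Bu (5 mol %), H2 (8 atm), i-PrOH, 25 °C
Reagents that add atoms: none
Why: Noyori-type bifunctional ketone hydrogenation under dynamic kinetic resolution: the catalytic alkoxide racemises the doubly activated α-C–H of 6 faster than the slow enantiomer is reduced. The catalyst sets C1 by its facial preference for aryl ketones and sets C2 by reducing the (R)-ketone preferentially, in the sense that matches Felkin–Anh delivery, so the (1R,2R) (syn) alcohol should result. Any 7 that cyclises under the basic conditions would give 8, the product of the next step, stereospecifically.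

Step 5
Reactants: 7 4-fluoro-3-[(1R,2R)-1-hydroxy-1-(3,4,5-trimethoxyphenyl)propan-2-yl]-5-methoxybenzonitrile
Product: 8 (2R,3R)-7-methoxy-3-methyl-2-(3,4,5-trimethoxyphenyl)-2,3-dihydro-1-benzofuran-5-carbonitrile
Conditions: KN(SiMe3)2 (1.05 equiv), THF, −20 → 25 °C
Reagents that add atoms: none
Why: KN(SiMe3)2 converts the hydroxyl group of 7 into its potassium alkoxide, which adds to the fluorine-bearing carbon C7a to give a Meisenheimer anion delocalised onto C5 and the nitrile; loss of fluoride restores ring A and completes O1–C7a. The closest known reaction type is the intramolecular SNAr etherification of 2-(2-fluoroaryl)ethanols that carry a para acceptor, a standard closure of 2,3-dihydrobenzofurans. Ring B closes in a 5-exo-trig mode by attack at the ipso carbon. No stereocentre is created and no bond to C2 or C3 is broken, so the (1R,2R) configuration of 7 becomes (2R,3R) in 8, and the trans relation follows from the syn alcohol. The step needs ipso substitution at C7a in preference to addition to the nitrile, displacement of the C7 methoxy group and intermolecular etherification; the para nitrile, fluoride as the best SNAr leaving group, the five-membered transition state and moderate dilution should secure this. Epimerisation is not expected, since the C3–H bond is only benzylic and the amide base is consumed by the alcohol.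

Step 6
Reactants: 8 (2R,3R)-7-methoxy-3-methyl-2-(3,4,5-trimethoxyphenyl)-2,3-dihydro-1-benzofuran-5-carbonitrile
Product: 10 (2R,3R)-7-methoxy-3-methyl-2-(3,4,5-trimethoxyphenyl)-2,3-dihydro-1-benzofuran-5-carbaldehyde, via N-(diisobutylalumanyl)aldimine 9 (not isolated)
Conditions: i-Bu2AlH (DIBAL-H, 1.3 equiv), CH2Cl2, −78 °C; then aq. potassium sodium tartrate, aq. citric acid, 0 °C
Reagents that add atoms: water, O
Why: Partial reduction of an aryl nitrile: one hydride adds to give the aluminium iminate 9, which is stable at −78 °C and is hydrolysed to the aldehyde on mildly acidic work-up. Aryl ethers and the dihydrobenzofuran are inert to the hydride at this temperature, and the weak acid of the work-up should not ionise C2.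

Step 7
Reactants: 10 (2R,3R)-7-methoxy-3-methyl-2-(3,4,5-trimethoxyphenyl)-2,3-dihydro-1-benzofuran-5-carbaldehyde; 11 5-(ethylsulfonyl)-1-phenyl-1H-tetrazole
Product: 12 (2R,3R)-7-methoxy-3-methyl-5-[(E)-prop-1-en-1-yl]-2-(3,4,5-trimethoxyphenyl)-2,3-dihydro-1-benzofuran (CNP0219898.1)
Conditions: 11, KN(SiMe3)2, DME, −60 °C; then 10, −60 → 20 °C
Reagents that add atoms: none
Why: Julia–Kocienski olefination: the metallated sulfone adds to the aldehyde, the phenyltetrazolyl group migrates to oxygen (Smiles rearrangement) and SO2 and the tetrazolate are eliminated. The potassium counter-ion in DME favours the (E)-alkene, and the purely basic conditions leave the C2 benzylic ether and both stereocentres untouched.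

## Compound list

1 | 4-amino-3-methoxybenzonitrile | N#Cc1ccc(N)c(OC)c1 | starting material
2 | 4-amino-3-bromo-5-methoxybenzonitrile | N#Cc1cc(Br)c(N)c(OC)c1 | intermediate
3 | 2-bromo-4-cyano-6-methoxybenzenediazonium tetrafluoroborate | N#[N+]c1c(Br)cc(C#N)cc1OC.F[B-](F)(F)F | intermediate
4 | 3-bromo-4-fluoro-5-methoxybenzonitrile | N#Cc1cc(Br)c(F)c(OC)c1 | intermediate
5 | 1-(3,4,5-trimethoxyphenyl)propan-1-one | CCC(=O)c1cc(OC)c(OC)c(OC)c1 | starting material
6 | racemic 4-fluoro-3-methoxy-5-[1-oxo-1-(3,4,5-trimethoxyphenyl)propan-2-yl]benzonitrile | CC(C(=O)c1cc(OC)c(OC)c(OC)c1)c1cc(C#N)cc(OC)c1F | intermediate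
7 | 4-fluoro-3-[(1R,2R)-1-hydroxy-1-(3,4,5-trimethoxyphenyl)propan-2-yl]-5-methoxybenzonitrile | C[C@H](c1cc(C#N)cc(OC)c1F)[C@@H](O)c1cc(OC)c(OC)c(OC)c1 | intermediate
8 | (2R,3R)-7-methoxy-3-methyl-2-(3,4,5-trimethoxyphenyl)-2,3-dihydro-1-benzofuran-5-carbonitrile | N#Cc1cc(OC)c2c(c1)[C@@H](C)[C@H](c1cc(OC)c(OC)c(OC)c1)O2 | intermediate
9 | N-[bis(2-methylpropyl)alumanyl]-1-[(2R,3R)-7-methoxy-3-methyl-2-(3,4,5-trimethoxyphenyl)-2,3-dihydro-1-benzofuran-5-yl]methanimine | CC(C)C[Al](CC(C)C)N=Cc1cc(OC)c2c(c1)[C@@H](C)[C@H](c1cc(OC)c(OC)c(OC)c1)O2 | intermediate
10 | (2R,3R)-7-methoxy-3-methyl-2-(3,4,5-trimethoxyphenyl)-2,3-dihydro-1-benzofuran-5-carbaldehyde | O=Cc1cc(OC)c2c(c1)[C@@H](C)[C@H](c1cc(OC)c(OC)c(OC)c1)O2 | intermediate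
11 | 5-(ethylsulfonyl)-1-phenyl-1H-tetrazole | CCS(=O)(=O)c1nnnn1-c1ccccc1 | starting material
12 | (2R,3R)-7-methoxy-3-methyl-5-[(E)-prop-1-en-1-yl]-2-(3,4,5-trimethoxyphenyl)-2,3-dihydro-1-benzofuran | C/C=C/c1cc(OC)c2c(c1)[C@@H](C)[C@H](c1cc(OC)c(OC)c(OC)c1)O2 | target

Total step count: 7. Longest linear sequence: 7 steps (1 → 12); ketone 5 and sulfone 11 enter as purchased materials.

## Least certain steps

**Step 5 (key step).** Ipso attack at C7a may be slow, because this carbon is flanked by the donor methoxy group at C7 and by the branched C3 substituent. Slow closure would leave time for addition of the alkoxide or of residual amide base to the nitrile, or for intermolecular etherification. The fallback changes the activating group before the ring is closed. It sets out from 7: reduction with excess i-Bu2AlH at −78 °C and hydrolytic work-up should give 4-fluoro-3-[(1R,2R)-1-hydroxy-1-(3,4,5-trimethoxyphenyl)propan-2-yl]-5-methoxybenzaldehyde F1. Its formyl group is as strong a para acceptor as the nitrile, and alkoxide addition to it is reversible. Closure with Cs2CO3 in DMF at 60 °C, with no amide base present, would give aldehyde 10 directly. The fallback rejoins the route at 10, and 8 is bypassed.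

**Step 4.** The catalyst may not discriminate well enough between the two rapidly equilibrating enantiomers of 6, whose α-aryl group is bulky and ortho-disubstituted, so that diastereo- or enantioselectivity falls short. The nitrile may also bind to ruthenium and slow turnover, and under base the enolate oxygen could attack C7a and aromatise to a benzofuran, erasing both centres. The fallback separates relative from absolute control and sets out from 6:
- Substrate-controlled Felkin–Anh reduction with LiBH(s-Bu)3 in THF at −78 °C should give the racemic syn alcohol rac-(1R,2R)-4-fluoro-3-[1-hydroxy-1-(3,4,5-trimethoxyphenyl)propan-2-yl]-5-methoxybenzonitrile F2.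
- Esterification with (S)-2-methoxy-2-phenylacetic acid (DCC, DMAP) gives two diastereomeric esters: (1R,2R)-2-(5-cyano-2-fluoro-3-methoxyphenyl)-1-(3,4,5-trimethoxyphenyl)propyl (2S)-2-methoxy-2-phenylacetate F3 and (1S,2S)-2-(5-cyano-2-fluoro-3-methoxyphenyl)-1-(3,4,5-trimethoxyphenyl)propyl (2S)-2-methoxy-2-phenylacetate F4. These are separated by chromatography.
- Hydrolysis of F3 with LiOH in aqueous THF at 0 °C returns to the route at 7.

**Step 3.** The product 6 is more acidic than 5 and is held as its potassium enolate at 80 °C. Attack of the enolate oxygen on the activated C–F carbon would close an achiral 2-aryl-3-methylbenzofuran. Slow reductive elimination from the hindered secondary enolate could also let protodebromination of 4 compete. The fallback couples a preformed enol silane under conditions that do not deprotonate the product. It sets out from 5: silylation (Me3SiCl, Et3N, NaI, MeCN) gives (Z)-trimethyl{[1-(3,4,5-trimethoxyphenyl)prop-1-en-1-yl]oxy}silane F5. F5 is then arylated by 4 with Pd2(dba)3, P(t-Bu)3, Bu3SnF and CsF in toluene at 85 °C (fluoride-promoted arylation through the tin enolate), and the route is rejoined at 6.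

**Step 2.** Heterolytic loss of N2 from the diazonium ion 3 is slowed by the para nitrile, so hydrodediazoniation, arylation of the solvent and tar formation can compete with fluoride capture. The fallback replaces the direct C–N to C–F exchange by C–N to C–O to C–F and sets out from 2:
- Diazotisation with NaNO2 in aqueous H2SO4 at 0 °C gives 2-bromo-4-cyano-6-methoxybenzenediazonium hydrogensulfate F6.
- Hydrolysis with Cu2O and Cu(NO3)2 in water at room temperature gives 3-bromo-4-hydroxy-5-methoxybenzonitrile F7.
- Treatment with SO2F2 and NMe4F in DMF converts the phenol through 2-bromo-4-cyano-6-methoxyphenyl sulfurofluoridate F8 into the aryl fluoride (deoxyfluorination by concerted substitution, favoured by the para nitrile). The route is rejoined at 4.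

**Step 7.** Addition of the metallated sulfone to an aromatic aldehyde may be less stereoselective than to aliphatic ones, giving some (Z)-alkene that is hard to separate from 12. The fallback sets out from 10 and uses a different olefination, the Takai–Utimoto ethylidenation with CH3CHI2 and CrCl2 (divalent chromium) in THF at room temperature. It is reliably E-selective for aryl aldehydes and arrives directly at 12 without any new isolable compound.

## Further compounds

F1 | step 5 | 4-fluoro-3-[(1R,2R)-1-hydroxy-1-(3,4,5-trimethoxyphenyl)propan-2-yl]-5-methoxybenzaldehyde | C[C@H](c1cc(C=O)cc(OC)c1F)[C@@H](O)c1cc(OC)c(OC)c(OC)c1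
F2 | step 4 | rac-(1R,2R)-4-fluoro-3-[1-hydroxy-1-(3,4,5-trimethoxyphenyl)propan-2-yl]-5-methoxybenzonitrile (1:1 mixture of the 1R,2R and 1S,2S enantiomers) | C[C@H](c1cc(C#N)cc(OC)c1F)[C@@H](O)c1cc(OC)c(OC)c(OC)c1.C[C@@H](c1cc(C#N)cc(OC)c1F)[C@H](O)c1cc(OC)c(OC)c(OC)c1
F3 | step 4 | (1R,2R)-2-(5-cyano-2-fluoro-3-methoxyphenyl)-1-(3,4,5-trimethoxyphenyl)propyl (2S)-2-methoxy-2-phenylacetate | C[C@H](c1cc(C#N)cc(OC)c1F)[C@@H](OC(=O)[C@@H](OC)c1ccccc1)c1cc(OC)c(OC)c(OC)c1
F4 | step 4 | (1S,2S)-2-(5-cyano-2-fluoro-3-methoxyphenyl)-1-(3,4,5-trimethoxyphenyl)propyl (2S)-2-methoxy-2-phenylacetate | C[C@@H](c1cc(C#N)cc(OC)c1F)[C@H](OC(=O)[C@@H](OC)c1ccccc1)c1cc(OC)c(OC)c(OC)c1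
F5 | step 3 | (Z)-trimethyl{[1-(3,4,5-trimethoxyphenyl)prop-1-en-1-yl]oxy}silane | C/C=C(\O[Si](C)(C)C)c1cc(OC)c(OC)c(OC)c1
F6 | step 2 | 2-bromo-4-cyano-6-methoxybenzenediazonium hydrogensulfate | N#[N+]c1c(Br)cc(C#N)cc1OC.OS(=O)(=O)[O-]
F7 | step 2 | 3-bromo-4-hydroxy-5-methoxybenzonitrile | N#Cc1cc(Br)c(O)c(OC)c1
F8 | step 2 | 2-bromo-4-cyano-6-methoxyphenyl sulfurofluoridate | N#Cc1cc(Br)c(OS(=O)(=O)F)c(OC)c1
F0 | step 7 | none | none
A1 | alternative 1 | (2R,3R)-7-methoxy-3-methyl-5-[(E)-prop-1-en-1-yl]-2-(3,4,5-trimethoxyphenyl)-2,3-dihydro-1-benzofuran-4-ol | C/C=C/c1cc(OC)c2c(c1O)[C@@H](C)[C@H](c1cc(OC)c(OC)c(OC)c1)O2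
A2 | alternative 1 | pentacarbonyl{methoxy[(4R,5R)-4-methyl-5-(3,4,5-trimethoxyphenyl)-4,5-dihydrofuran-2-yl]methylidene}chromium | COC(C1=C[C@@H](C)[C@H](c2cc(OC)c(OC)c(OC)c2)O1)=[Cr](=C=O)(=C=O)(=C=O)(=C=O)=C=O
A3 | alternative 1 | (E)-pent-3-en-1-yne | C#C/C=C/C
A4 | alternative 2 | (2R,3R)-5-({[tert-butyl(dimethyl)silyl]oxy}methyl)-3-methyl-2-(3,4,5-trimethoxyphenyl)-2,3-dihydro-1-benzofuran-7-ol | CC(C)(C)[Si](C)(C)OCc1cc(O)c2c(c1)[C@@H](C)[C@H](c1cc(OC)c(OC)c(OC)c1)O2
A5 | alternative 2 | tert-butyl({5-[(1R,2S)-1-(ethynyloxy)-1-(3,4,5-trimethoxyphenyl)propan-2-yl]furan-3-yl}methoxy)dimethylsilane | C[C@H](c1cc(CO[Si](C)(C)C(C)(C)C)co1)[C@@H](OC#C)c1cc(OC)c(OC)c(OC)c1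
A6 | alternative 3 | (2R,3R)-7-methoxy-3-methyl-2-(3,4,5-trimethoxyphenyl)-2,3-dihydro-1-benzofuran-5-carbaldehyde | O=Cc1cc(OC)c2c(c1)[C@@H](C)[C@H](c1cc(OC)c(OC)c(OC)c1)O2
A7 | alternative 3 | 4-hydroxy-3-[(2R)-1-hydroxy-1-(3,4,5-trimethoxyphenyl)propan-2-yl]-5-methoxybenzaldehyde (either C1 epimer) | C[C@H](c1cc(C=O)cc(OC)c1O)C(O)c1cc(OC)c(OC)c(OC)c1
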